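## Retrosynthetic overview

- Ring C is cut at O1–C8a, C4–C4a and O1–C2. Ring A becomes an aryne; ring B together with C2, C3, C4 and O1 becomes a 2-arylacrylic acid. The two are joined in one operation: aryne insertion into the acid O–C(acyl) bond, then oxa-Michael closure.
- Enabling feature: C8a and C4a are adjacent carbons of ring A carrying the ether oxygen O1 and the acyl carbon C4, and C2 lies β to the C4 carbonyl. The C7 oxygen is para to C4a and cannot steer the aryne, so a bromine at C5 is carried as a regiocontrol element and removed afterwards.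
- C3 is an enolisable α-aryl ketone centre. It is left racemic in the key step and set afterwards as 3R by transfer hydrogenation with dynamic kinetic resolution (cis-(3R,4R)-4-ol) and reoxidation. MOM ethers mask both phenols.
- Rings A and B are bought as benzene derivatives; ring C is the only ring formed. The acid comes from 2'-hydroxy-3',4'-dimethoxyacetophenone (bromination, MOM, branched-selective prenyl coupling, Shapiro carboxylation); the aryne precursor comes from 4-(methoxymethoxy)phenol.

Key step: step 8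

Assumption: 4-(methoxymethoxy)phenol is taken as a catalogue compound; the target SMILES corresponds to the 3R configuration.

## Route

Step 1
Reactants: 1 1-(2-hydroxy-3,4-dimethoxyphenyl)ethan-1-one
Product: 2 1-(5-bromo-2-hydroxy-3,4-dimethoxyphenyl)ethan-1-one
Conditions: NBS (1.05 equiv), MeCN, 0 °C to rt
Reagents that add atoms: N-bromosuccinimide, O=C1CCC(=O)N1Br
Why: Electrophilic aromatic bromination; C5' is para to the free OH and ortho to the 4'-OMe and is the only free position activated by both, while the acetyl group deactivates C6'.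

Step 2
Reactants: 2 1-(5-bromo-2-hydroxy-3,4-dimethoxyphenyl)ethan-1-one
Product: 3 1-[5-bromo-3,4-dimethoxy-2-(methoxymethoxy)phenyl]ethan-1-one
Conditions: NaH (1.1 equiv), MOMCl, DMF, 0 °C
Reagents that add atoms: chloromethyl methyl ether, COCCl
Why: Williamson-type O-alkylation of the sodium phenoxide; the MOM ether should withstand the organolithium, fluoride and palladium steps that follow.

Step 3
Reactants: 3 1-[5-bromo-3,4-dimethoxy-2-(methoxymethoxy)phenyl]ethan-1-one; 4 4,4,5,5-tetramethyl-2-(3-methylbut-2-en-1-yl)-1,3,2-dioxaborolane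
Product: 5 1-[3,4-dimethoxy-2-(methoxymethoxy)-5-(2-methylbut-3-en-2-yl)phenyl]ethan-1-one
Conditions: Pd(OAc)2 (3 mol%), dicyclohexylbiarylphosphine ligand (6 mol%, chosen for branched selectivity), K3PO4 (aq), MeCN, 70 °C
Reagents that add atoms: none
Why: Suzuki–Miyaura coupling of a 3,3-disubstituted allylboronate; transmetalation with allyl transposition (SE2') places palladium on the tertiary carbon, and a ligand that makes reductive elimination faster than allyl isomerisation should give the branched 1,1-dimethylallyl arene (ligand-controlled γ-selective allyl–aryl coupling).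

Step 4
Reactants: 5 1-[3,4-dimethoxy-2-(methoxymethoxy)-5-(2-methylbut-3-en-2-yl)phenyl]ethan-1-one; 6 2,4,6-triisopropylbenzenesulfonohydrazide
Product: 7 N'-{1-[3,4-dimethoxy-2-(methoxymethoxy)-5-(2-methylbut-3-en-2-yl)phenyl]ethylidene}-2,4,6-triisopropylbenzenesulfonohydrazide
Conditions: PPTS (cat.), THF, rt
Reagents that add atoms: none
Why: Condensation of the methyl ketone with the sulfonyl hydrazide gives the trisylhydrazone needed for the Shapiro reaction; the mild acid catalyst should leave the MOM acetal intact.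

Step 5
Reactants: 7 N'-{1-[3,4-dimethoxy-2-(methoxymethoxy)-5-(2-methylbut-3-en-2-yl)phenyl]ethylidene}-2,4,6-triisopropylbenzenesulfonohydrazide
Product: 9 2-[3,4-dimethoxy-2-(methoxymethoxy)-5-(2-methylbut-3-en-2-yl)phenyl]prop-2-enoic acid, via vinyllithium 8 (not isolated)
Conditions: n-BuLi (2.2 equiv), THF, –78 °C to 0 °C; then CO2, –78 °C; then dilute HCl to pH 3, 0 °C
Reagents that add atoms: carbon dioxide, O=C=O
Why: Shapiro reaction; double deprotonation, loss of arenesulfinate and N2 should give the 1-arylvinyllithium regiospecifically (the methyl group holds the only α-hydrogens), and carboxylation gives the 2-arylacrylic acid.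

Step 6
Reactants: 10 4-(methoxymethoxy)phenol
Product: 11 2,6-dibromo-4-(methoxymethoxy)phenol
Conditions: NBS (2.1 equiv), i-Pr2NH (10 mol%), CH2Cl2, 0 °C to rt
Reagents that add atoms: N-bromosuccinimide, O=C1CCC(=O)N1Br
Why: Amine-catalysed ortho-bromination of a phenol; both positions ortho to the free OH are brominated because the para position is blocked.

Step 7
Reactants: 11 2,6-dibromo-4-(methoxymethoxy)phenol
Product: 15 2-bromo-4-(methoxymethoxy)-6-(trimethylsilyl)phenyl trifluoromethanesulfonate, via silyl ether 12 (not isolated), via aryllithium 13 (not isolated), via lithium phenolate 14 (not isolated)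
Conditions: HMDS, THF, 70 °C, then evaporation; n-BuLi (1.05 equiv), THF, –100 °C to –78 °C; Tf2O, –78 °C to rt
Reagents that add atoms: hexamethyldisilazane, C[Si](C)(C)N[Si](C)(C)C; trifluoromethanesulfonic anhydride, O=S(=O)(OS(=O)(=O)C(F)(F)F)C(F)(F)F
Why: Standard silylaryl triflate synthesis (O-silylation, bromine–lithium exchange at one of two equivalent bromines, retro-Brook shift of silicon from O to C, triflation of the phenolate); the second bromine stays as the regiocontrol element of the aryne.

Step 8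
Reactants: 9 2-[3,4-dimethoxy-2-(methoxymethoxy)-5-(2-methylbut-3-en-2-yl)phenyl]prop-2-enoic acid; 15 2-bromo-4-(methoxymethoxy)-6-(trimethylsilyl)phenyl trifluoromethanesulfonate
Product: 19 rac-5-bromo-3-[3,4-dimethoxy-2-(methoxymethoxy)-5-(2-methylbut-3-en-2-yl)phenyl]-7-(methoxymethoxy)-2,3-dihydro-4H-chromen-4-one, via aryne 16 (not isolated), via aryl carbanion 17 (not isolated), via phenolate enone 18 (not isolated)
Conditions: CsF (4 equiv), 15 (1.3 equiv), THF, 125 °C, sealed tube
Reagents that add atoms: none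
Why: Fluoride desilylation of 15 with loss of triflate gives aryne 16, the carboxylate of 9 adds through oxygen to the aryne carbon remote from bromine (O1–C8a), the aryl carbanion 17 that results at C4a attacks the adjacent ester carbonyl and the four-membered adduct opens to ketone phenolate 18 (C4–C4a, in sum an insertion of the aryne into the O–C(acyl) bond), and the phenolate oxygen then adds to the CH2 terminus of the 1-arylvinyl ketone (O1–C2) before the enolate is protonated. The closest known reaction type is the CsF-mediated insertion of arynes from silylaryl triflates into the C–O bond of α,β-unsaturated carboxylic acids with in situ oxa-Michael closure to chroman-4-ones. Ring C, the only ring closed, forms by 6-endo-trig conjugate addition of the phenolate. C3 is formed by uncontrolled protonation of the enolate and is racemic, which is accepted because this α-aryl ketone centre equilibrates under the basic conditions and is set in steps 10 and 11. The step needs oxygen on C8a and acyl on C4a rather than the reverse, and the bromine on the carbon next to the C4a aryne carbon secures this: by its inductive effect and the resulting aryne distortion the nucleophile adds to the remote aryne carbon so that the charge develops beside the halogen, which outweighs the weak bias of the more distant MOM-oxy group. Attack of the carbanion at the carbonyl carbon rather than at the acrylate β-carbon follows from the geometry of the Z-configured aryl ester, in which only the carbonyl carbon lies within reach.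

Step 9
Reactants: 19 rac-5-bromo-3-[3,4-dimethoxy-2-(methoxymethoxy)-5-(2-methylbut-3-en-2-yl)phenyl]-7-(methoxymethoxy)-2,3-dihydro-4H-chromen-4-one
Product: 20 rac-3-[3,4-dimethoxy-2-(methoxymethoxy)-5-(2-methylbut-3-en-2-yl)phenyl]-7-(methoxymethoxy)-2,3-dihydro-4H-chromen-4-one
Conditions: Pd(OAc)2 (5 mol%), PPh3 (20 mol%), HCO2Na (3 equiv), DMF, 80 °C
Reagents that add atoms: none
Why: Palladium-catalysed hydrodehalogenation with formate as hydride source, helped by the ortho carbonyl that activates the C5–Br bond; the terminal alkene has no allylic hydrogens and cannot be isomerised, and C3 is still racemic so the medium cannot harm it.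

Step 10
Reactants: 20 rac-3-[3,4-dimethoxy-2-(methoxymethoxy)-5-(2-methylbut-3-en-2-yl)phenyl]-7-(methoxymethoxy)-2,3-dihydro-4H-chromen-4-one
Product: 21 (3R,4R)-3-[3,4-dimethoxy-2-(methoxymethoxy)-5-(2-methylbut-3-en-2-yl)phenyl]-7-(methoxymethoxy)-3,4-dihydro-2H-chromen-4-ol
Conditions: RuCl(p-cymene)[(R,R)-TsDPEN] (2 mol%), HCO2H/Et3N (5:2), EtOAc, 40 °C
Reagents that add atoms: none
Why: Noyori–Ikariya asymmetric transfer hydrogenation with dynamic kinetic resolution; triethylamine racemises C3 through the enol faster than reduction, and the (R,R)-catalyst is expected to give the 4R carbinol (as with 4-chromanone) with hydride delivered anti to the aryl group, so the cis-(3R,4R) alcohol should form and fix C3 as R.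

Step 11
Reactants: 21 (3R,4R)-3-[3,4-dimethoxy-2-(methoxymethoxy)-5-(2-methylbut-3-en-2-yl)phenyl]-7-(methoxymethoxy)-3,4-dihydro-2H-chromen-4-ol
Product: 22 (3R)-3-[3,4-dimethoxy-2-(methoxymethoxy)-5-(2-methylbut-3-en-2-yl)phenyl]-7-(methoxymethoxy)-2,3-dihydro-4H-chromen-4-one
Conditions: Dess–Martin periodinane (1.3 equiv), CH2Cl2, 0 °C to rt; Na2S2O3/pH 7 buffer work-up
Reagents that add atoms: none
Why: Dess–Martin oxidation of the benzylic secondary alcohol under base-free conditions should return the C4 ketone without enolisation, so the 3R configuration from step 10 is kept.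

Step 12
Reactants: 22 (3R)-3-[3,4-dimethoxy-2-(methoxymethoxy)-5-(2-methylbut-3-en-2-yl)phenyl]-7-(methoxymethoxy)-2,3-dihydro-4H-chromen-4-one
Product: 23 pervilleanone, (3R)-7-hydroxy-3-[2-hydroxy-3,4-dimethoxy-5-(2-methylbut-3-en-2-yl)phenyl]-2,3-dihydro-4H-chromen-4-one
Conditions: Me2BBr (5 equiv), CH2Cl2, –78 °C; then THF/aq NaHCO3, 0 °C
Reagents that add atoms: none
Why: Lewis acid cleavage of both MOM acetals (bromomethyl ether formation, then hydrolysis on work-up); at –78 °C without base the α-aryl ketone centre should not epimerise, and the aryl methyl ethers and the alkene should not react.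

## Compound list

1 | 1-(2-hydroxy-3,4-dimethoxyphenyl)ethan-1-one | CC(=O)c1ccc(OC)c(OC)c1O | starting material
2 | 1-(5-bromo-2-hydroxy-3,4-dimethoxyphenyl)ethan-1-one | CC(=O)c1cc(Br)c(OC)c(OC)c1O | intermediate
3 | 1-[5-bromo-3,4-dimethoxy-2-(methoxymethoxy)phenyl]ethan-1-one | CC(=O)c1cc(Br)c(OC)c(OC)c1OCOC | intermediate
4 | 4,4,5,5-tetramethyl-2-(3-methylbut-2-en-1-yl)-1,3,2-dioxaborolane (prenylboronic acid pinacol ester) | CC(C)=CCB1OC(C)(C)C(C)(C)O1 | starting material
5 | 1-[3,4-dimethoxy-2-(methoxymethoxy)-5-(2-methylbut-3-en-2-yl)phenyl]ethan-1-one | CC(=O)c1cc(C(C)(C)C=C)c(OC)c(OC)c1OCOC | intermediate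
6 | 2,4,6-triisopropylbenzenesulfonohydrazide | CC(C)c1cc(C(C)C)c(S(=O)(=O)NN)c(C(C)C)c1 | starting material
7 | trisylhydrazone of 5 | CC(=NNS(=O)(=O)c1c(C(C)C)cc(C(C)C)cc1C(C)C)c1cc(C(C)(C)C=C)c(OC)c(OC)c1OCOC | intermediate
8 | 1-[3,4-dimethoxy-2-(methoxymethoxy)-5-(2-methylbut-3-en-2-yl)phenyl]vinyllithium | [Li]C(=C)c1cc(C(C)(C)C=C)c(OC)c(OC)c1OCOC | intermediate
9 | 2-[3,4-dimethoxy-2-(methoxymethoxy)-5-(2-methylbut-3-en-2-yl)phenyl]prop-2-enoic acid | C=C(C(=O)O)c1cc(C(C)(C)C=C)c(OC)c(OC)c1OCOC | intermediate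
10 | 4-(methoxymethoxy)phenol | COCOc1ccc(O)cc1 | starting material
11 | 2,6-dibromo-4-(methoxymethoxy)phenol | COCOc1cc(Br)c(O)c(Br)c1 | intermediate
12 | [2,6-dibromo-4-(methoxymethoxy)phenoxy]trimethylsilane | COCOc1cc(Br)c(O[Si](C)(C)C)c(Br)c1 | intermediate
13 | 3-bromo-5-(methoxymethoxy)-2-(trimethylsilyloxy)phenyllithium | COCOc1cc(Br)c(O[Si](C)(C)C)c([Li])c1 | intermediate
14 | lithium 2-bromo-4-(methoxymethoxy)-6-(trimethylsilyl)phenolate | COCOc1cc(Br)c([O-])c([Si](C)(C)C)c1.[Li+] | intermediate
15 | 2-bromo-4-(methoxymethoxy)-6-(trimethylsilyl)phenyl trifluoromethanesulfonate | COCOc1cc(Br)c(OS(=O)(=O)C(F)(F)F)c([Si](C)(C)C)c1 | intermediate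
16 | 3-bromo-5-(methoxymethoxy)benzyne | COCOC1=CC#CC(Br)=C1 | intermediate
17 | caesium salt of the 2-carbanion of 3-bromo-5-(methoxymethoxy)phenyl 2-arylacrylate | C=C(C(=O)Oc1cc(OCOC)cc(Br)[c-]1)c1cc(C(C)(C)C=C)c(OC)c(OC)c1OCOC.[Cs+] | intermediate
18 | caesium 3-bromo-2-(2-arylacryloyl)-5-(methoxymethoxy)phenolate | C=C(C(=O)c1c(Br)cc(OCOC)cc1[O-])c1cc(C(C)(C)C=C)c(OC)c(OC)c1OCOC.[Cs+] | intermediate
19 | rac-5-bromo-3-[3,4-dimethoxy-2-(methoxymethoxy)-5-(2-methylbut-3-en-2-yl)phenyl]-7-(methoxymethoxy)-2,3-dihydro-4H-chromen-4-one | C=CC(C)(C)c1cc(C2COc3cc(OCOC)cc(Br)c3C2=O)c(OCOC)c(OC)c1OC | intermediate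
20 | rac-3-[3,4-dimethoxy-2-(methoxymethoxy)-5-(2-methylbut-3-en-2-yl)phenyl]-7-(methoxymethoxy)-2,3-dihydro-4H-chromen-4-one | C=CC(C)(C)c1cc(C2COc3cc(OCOC)ccc3C2=O)c(OCOC)c(OC)c1OC | intermediate
21 | (3R,4R)-3-[3,4-dimethoxy-2-(methoxymethoxy)-5-(2-methylbut-3-en-2-yl)phenyl]-7-(methoxymethoxy)-3,4-dihydro-2H-chromen-4-ol (3-aryl and 4-OH cis) | C=CC(C)(C)c1cc([C@@H]2COc3cc(OCOC)ccc3[C@@H]2O)c(OCOC)c(OC)c1OC | intermediate
22 | (3R)-3-[3,4-dimethoxy-2-(methoxymethoxy)-5-(2-methylbut-3-en-2-yl)phenyl]-7-(methoxymethoxy)-2,3-dihydro-4H-chromen-4-one | C=CC(C)(C)c1cc([C@@H]2COc3cc(OCOC)ccc3C2=O)c(OCOC)c(OC)c1OC | intermediate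
23 | pervilleanone, (3R)-7-hydroxy-3-[2-hydroxy-3,4-dimethoxy-5-(2-methylbut-3-en-2-yl)phenyl]-2,3-dihydro-4H-chromen-4-one | C=CC(C)(C)c1cc([C@@H]2COc3cc(O)ccc3C2=O)c(O)c(OC)c1OC | target

## Step count and risks

Total step count: 12. Longest linear sequence: 10 steps (steps 1 to 5, then 8 to 12).

**Step 8.** The aryl carbanion may be protonated before the acyl shift, which would stop the cascade at the aryl ester. The carboxylate may add to the wrong aryne carbon. The acrylic acid may oligomerise at 125 °C, and the product enolate may be arylated by surplus aryne.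

Fallback, without an aryne, from hydrazone 7 to compound 20. Commercial 2,4-dihydroxybenzaldehyde is alkylated selectively at the non-chelated 4-OH (MOMCl, K2CO3, acetone) to 2-hydroxy-4-(methoxymethoxy)benzaldehyde F1. F1 is converted to its sodium phenoxide (NaH, THF) and treated at –78 °C with vinyllithium 8, generated from 7 as in step 5, to give 2-{1-hydroxy-2-[3,4-dimethoxy-2-(methoxymethoxy)-5-(2-methylbut-3-en-2-yl)phenyl]prop-2-en-1-yl}-5-(methoxymethoxy)phenol F2. Oxidation of the allylic, benzylic alcohol with MnO2 in CH2Cl2 gives 1-[2-hydroxy-4-(methoxymethoxy)phenyl]-2-[3,4-dimethoxy-2-(methoxymethoxy)-5-(2-methylbut-3-en-2-yl)phenyl]prop-2-en-1-one F3. Catalytic Et3N in MeOH then closes ring C by oxa-Michael addition to give 20, and steps 10 to 12 follow; the bromine and step 9 are not needed.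

**Step 3.** The allyl group may isomerise on palladium before reductive elimination and give the linear prenyl isomer. Coupling at the ortho-substituted bromide may be slow, and the boronate may protodeboronate.

Fallback, by sigmatropic rearrangement, from compound 1 to compound 5. Compound 1 is O-alkylated with 2-methylbut-3-yn-2-yl trifluoroacetate (DBU, CuCl2 cat., MeCN, 0 °C) to 1-[3,4-dimethoxy-2-(2-methylbut-3-yn-2-yloxy)phenyl]ethan-1-one F4. Semihydrogenation (H2, Pd/CaCO3 poisoned with Pb(OAc)2, quinoline) gives 1-[3,4-dimethoxy-2-(2-methylbut-3-en-2-yloxy)phenyl]ethan-1-one F5. Heating in N,N-diethylaniline at about 150 °C should bring about an aromatic Claisen shift to a blocked ortho carbon followed by a Cope shift to the free para position, giving 1-[2-hydroxy-3,4-dimethoxy-5-(2-methylbut-3-en-2-yl)phenyl]ethan-1-one F6. MOM protection as in step 2 gives 5.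

**Step 12.** Lewis acid-promoted enolisation during acetal cleavage may erode the configuration at C3, and cleavage of the hindered 2'-acetal may be incomplete.

Fallback, by a protecting-group switch before C3 is set, from compound 20 to compound 23. Both MOM groups are removed at the racemic stage (HCl, MeOH, 40 °C) to give rac-pervilleanone F7. Silylation (TIPSOTf, 2,6-lutidine, CH2Cl2) gives the racemic bis(triisopropylsilyl) ether F8. Transfer hydrogenation as in step 10 gives the cis-(3R,4R) bis(triisopropylsilyl) alcohol F9, and Dess–Martin oxidation as in step 11 gives the (3R) bis(triisopropylsilyl) ketone F10. Desilylation with HF·pyridine in THF at 0 °C, which is non-basic, gives 23.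

## Further compounds

F1 | step 8 | 2-hydroxy-4-(methoxymethoxy)benzaldehyde | COCOc1ccc(C=O)c(O)c1
F2 | step 8 | 2-{1-hydroxy-2-[3,4-dimethoxy-2-(methoxymethoxy)-5-(2-methylbut-3-en-2-yl)phenyl]prop-2-en-1-yl}-5-(methoxymethoxy)phenol (racemic) | C=C(C(O)c1ccc(OCOC)cc1O)c1cc(C(C)(C)C=C)c(OC)c(OC)c1OCOC
F3 | step 8 | 1-[2-hydroxy-4-(methoxymethoxy)phenyl]-2-[3,4-dimethoxy-2-(methoxymethoxy)-5-(2-methylbut-3-en-2-yl)phenyl]prop-2-en-1-one | C=C(C(=O)c1ccc(OCOC)cc1O)c1cc(C(C)(C)C=C)c(OC)c(OC)c1OCOC
F4 | step 3 | 1-[3,4-dimethoxy-2-(2-methylbut-3-yn-2-yloxy)phenyl]ethan-1-one | CC(=O)c1ccc(OC)c(OC)c1OC(C)(C)C#C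
F5 | step 3 | 1-[3,4-dimethoxy-2-(2-methylbut-3-en-2-yloxy)phenyl]ethan-1-one | CC(=O)c1ccc(OC)c(OC)c1OC(C)(C)C=C
F6 | step 3 | 1-[2-hydroxy-3,4-dimethoxy-5-(2-methylbut-3-en-2-yl)phenyl]ethan-1-one | CC(=O)c1cc(C(C)(C)C=C)c(OC)c(OC)c1O
F7 | step 12 | rac-7-hydroxy-3-[2-hydroxy-3,4-dimethoxy-5-(2-methylbut-3-en-2-yl)phenyl]-2,3-dihydro-4H-chromen-4-one | C=CC(C)(C)c1cc(C2COc3cc(O)ccc3C2=O)c(O)c(OC)c1OC
F8 | step 12 | rac-3-[3,4-dimethoxy-5-(2-methylbut-3-en-2-yl)-2-(triisopropylsilyloxy)phenyl]-7-(triisopropylsilyloxy)-2,3-dihydro-4H-chromen-4-one | C=CC(C)(C)c1cc(C2COc3cc(O[Si](C(C)C)(C(C)C)C(C)C)ccc3C2=O)c(O[Si](C(C)C)(C(C)C)C(C)C)c(OC)c1OC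
F9 | step 12 | (3R,4R)-3-[3,4-dimethoxy-5-(2-methylbut-3-en-2-yl)-2-(triisopropylsilyloxy)phenyl]-7-(triisopropylsilyloxy)-3,4-dihydro-2H-chromen-4-ol | C=CC(C)(C)c1cc([C@@H]2COc3cc(O[Si](C(C)C)(C(C)C)C(C)C)ccc3[C@@H]2O)c(O[Si](C(C)C)(C(C)C)C(C)C)c(OC)c1OC
F10 | step 12 | (3R)-3-[3,4-dimethoxy-5-(2-methylbut-3-en-2-yl)-2-(triisopropylsilyloxy)phenyl]-7-(triisopropylsilyloxy)-2,3-dihydro-4H-chromen-4-one | C=CC(C)(C)c1cc([C@@H]2COc3cc(O[Si](C(C)C)(C(C)C)C(C)C)ccc3C2=O)c(O[Si](C(C)C)(C(C)C)C(C)C)c(OC)c1OC
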